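**Retrosynthetic overview**

1. Target 31 comes from acid 30 by one fluoride deprotection; 30 comes from ring A phenol 26 by O-methylation at C1 and oxidation of the C6 CH2OPMB arm to CO2H.
2. Ring A (C1 OMe, C2 carbinol side chain, C3–H, C4–H, C5 O–ring B, C6 CO2H) has oxygen on C1 and C5 on either side of the carbon-substituted C6, next to the two adjacent CH positions. That is the pattern a vinylketene (C1, C4, C3, C2) plus an alkynyl ether (C5, C6) gives, so 26 is cut to diazo enone 21 and aryl ynol ether 14.
3. 14 comes from ring B phenol 7, trichloroethylene 8 and formaldehyde, so the crowded diaryl ether oxygen is bonded to an sp carbon and never to a second arene; 7 comes from creosol 1.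
4. 21 comes from (S)-leucic acid 15, whose carbinol carbon becomes the only stereocentre of the target.
5. Ring order: ring B is bought with creosol; ring A is the only ring built, in step 14.

Key step: step 14

Abbreviations: TBS = tert-butyldimethylsilyl; SEM = 2-(trimethylsilyl)ethoxymethyl; PMB = 4-methoxybenzyl; ArB = 2-{[(tert-butyldimethylsilyl)oxy]methyl}-4-methyl-6-{[2-(trimethylsilyl)ethoxy]methoxy}phenyl (protected ring B).

Remark: the carbinol carbon of the target is (S) (OH > aryl > CH2 > H), the same spatial arrangement as in (S)-leucic acid, so no inversion is planned; 2-[(4-methoxybenzyl)oxy]acetaldehyde, used only in one fallback, is taken as a purchasable reagent.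

**Route**

Step 1
Reactants: 1 creosol (2-methoxy-4-methylphenol)
Product: 3 2-hydroxy-3-methoxy-5-methylbenzaldehyde, via hydroxymethyl phenol 2 (not isolated)
Conditions: (CH2O)n, MgCl2, Et3N, MeCN, reflux
Reagents that add atoms: paraformaldehyde (formaldehyde), C=O
Why: Magnesium-phenoxide-directed ortho-formylation (Casnati–Skattebøl) hydroxymethylates the only free position ortho to the hydroxyl, and a second formaldehyde oxidises the benzylic alkoxide to the aldehyde, placing the future ring B CH2OH carbon.

Step 2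
Reactants: 3 2-hydroxy-3-methoxy-5-methylbenzaldehyde
Product: 4 2,3-dihydroxy-5-methylbenzaldehyde
Conditions: BBr3, CH2Cl2, −78 °C → 0 °C; H2O
Reagents that add atoms: none
Why: Lewis-acid-assisted SN2 demethylation of the aryl methyl ether frees the oxygen that ends as the ring B phenol, while the formyl group is only complexed and returns on aqueous work-up.

Step 3
Reactants: 4 2,3-dihydroxy-5-methylbenzaldehyde
Product: 5 2-hydroxy-5-methyl-3-{[2-(trimethylsilyl)ethoxy]methoxy}benzaldehyde
Conditions: NaH (2.1 equiv), DMSO–THF, 0 °C → rt; SEMCl (1.0 equiv)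
Reagents that add atoms: 2-(trimethylsilyl)ethoxymethyl chloride, C[Si](C)(C)CCOCCl
Why: Williamson-type alkylation of the dianion should occur on the C3 phenoxide, which is more basic and nucleophilic than the C2 phenoxide conjugated with and chelated to the formyl group, so one equivalent of SEMCl masks only the oxygen that must stay protected.

Step 4
Reactants: 5 2-hydroxy-5-methyl-3-{[2-(trimethylsilyl)ethoxy]methoxy}benzaldehyde
Product: 6 2-(hydroxymethyl)-4-methyl-6-{[2-(trimethylsilyl)ethoxy]methoxy}phenol
Conditions: NaBH4, MeOH–THF, 0 °C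
Reagents that add atoms: none
Why: Borohydride reduction of the aryl aldehyde is fast and leaves the acetal-type SEM ether untouched.

Step 5
Reactants: 6 2-(hydroxymethyl)-4-methyl-6-{[2-(trimethylsilyl)ethoxy]methoxy}phenol
Product: 7 ArB–OH (2-{[(tert-butyldimethylsilyl)oxy]methyl}-4-methyl-6-{[2-(trimethylsilyl)ethoxy]methoxy}phenol)
Conditions: TBSCl (1.05 equiv), imidazole, CH2Cl2, 0 °C
Reagents that add atoms: tert-butyldimethylsilyl chloride, CC(C)(C)[Si](C)(C)Cl
Why: Chemoselective imidazole-promoted silylation should take the unhindered primary benzylic hydroxyl in preference to the doubly ortho-substituted, hydrogen-bonded phenol, which stays free for the next step.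

Step 6
Reactants: 7 ArB–OH; 8 trichloroethylene
Product: 10 (E)-1,2-dichloroethenyl ArB ether, via dichloroacetylene 9 (not isolated)
Conditions: K2CO3, DMF, 70 °C
Reagents that add atoms: none
Why: Base dehydrochlorinates trichloroethylene to dichloroacetylene and the phenoxide adds to it anti (net addition–elimination on trichloroethylene), so the hindered ring B oxygen is bonded to a small linear carbon that later becomes C5 of ring A.

Step 7
Reactants: 10 (E)-1,2-dichloroethenyl ArB ether
Product: 13 3-(ArB-oxy)prop-2-yn-1-ol, via chloroethynyl ether 11 (not isolated), via lithium aryloxyacetylide 12 (not isolated)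
Conditions: n-BuLi (2.3 equiv), Et2O, −78 °C → −40 °C; (CH2O)n, −40 °C → rt; aq. NH4Cl; Et3N-deactivated silica
Reagents that add atoms: paraformaldehyde (formaldehyde), C=O
Why: n-BuLi eliminates HCl to the chloroalkyne and then exchanges Cl for Li, and the lithium aryloxyacetylide adds to formaldehyde (the standard dichlorovinyl ether route to substituted ynol ethers), installing the carbon that becomes the carboxyl carbon.

Step 8
Reactants: 13 3-(ArB-oxy)prop-2-yn-1-ol
Product: 14 3-[(4-methoxybenzyl)oxy]prop-1-yn-1-yl ArB ether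
Conditions: NaH, PMBCl, n-Bu4NI (cat.), THF–DMF, 0 °C → rt
Reagents that add atoms: 4-methoxybenzyl chloride, COc1ccc(CCl)cc1
Why: Williamson etherification of the primary propargylic alkoxide is chosen because ynol ethers tolerate base but hydrate under the acid needed for imidate benzylation.

Step 9
Reactants: 15 (S)-leucic acid ((S)-2-hydroxy-4-methylpentanoic acid)
Product: 16 methyl (S)-2-hydroxy-4-methylpentanoate
Conditions: MeOH, H2SO4 (cat.), reflux
Reagents that add atoms: methanol, CO
Why: Fischer esterification does not involve the stereocentre, so the (S) configuration bought with the acid is kept.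

Step 10
Reactants: 16 methyl (S)-2-hydroxy-4-methylpentanoate
Product: 17 methyl (S)-2-[(tert-butyldimethylsilyl)oxy]-4-methylpentanoate
Conditions: TBSCl, imidazole, DMF, rt
Reagents that add atoms: tert-butyldimethylsilyl chloride, CC(C)(C)[Si](C)(C)Cl
Why: Standard imidazole-promoted silylation of a secondary alcohol gives a bulky, non-chelating ether that protects the α-centre from epimerisation in the following steps.

Step 11
Reactants: 17 methyl (S)-2-[(tert-butyldimethylsilyl)oxy]-4-methylpentanoate
Product: 18 (S)-2-[(tert-butyldimethylsilyl)oxy]-4-methylpentanal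
Conditions: i-Bu2AlH (1.1 equiv), CH2Cl2, −78 °C; aq. potassium sodium tartrate (KNaC4H4O6)
Reagents that add atoms: none
Why: Partial reduction works because the tetrahedral aluminium hemiacetal of an α-silyloxy ester is stable at −78 °C until quench, so the aldehyde is released only on work-up and is not epimerised.

Step 12
Reactants: 18 (S)-2-[(tert-butyldimethylsilyl)oxy]-4-methylpentanal
Product: 19 (S,E)-5-[(tert-butyldimethylsilyl)oxy]-7-methyloct-3-en-2-one
Conditions: Ph3P=CHC(O)CH3, CH2Cl2, rt
Reagents that add atoms: 1-(triphenylphosphoranylidene)propan-2-one, CC(=O)C=P(c1ccccc1)(c1ccccc1)c1ccccc1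
Why: Wittig olefination with the stabilised acetonyl ylide is E-selective and too weakly basic to epimerise the α-silyloxy aldehyde.

Step 13
Reactants: 19 (S,E)-5-[(tert-butyldimethylsilyl)oxy]-7-methyloct-3-en-2-one
Product: 21 (S,E)-1-diazo-5-[(tert-butyldimethylsilyl)oxy]-7-methyloct-3-en-2-one, via trifluoroacetyl diketone 20 (not isolated)
Conditions: LiN(SiMe3)2, THF, −78 °C; CF3CO2CH2CF3; dilute HCl work-up, crude 20 used directly; MsN3, Et3N, H2O, MeCN, rt
Reagents that add atoms: methanesulfonyl azide, CS(=O)(=O)N=[N+]=[N-]; 2,2,2-trifluoroethyl trifluoroacetate, O=C(OCC(F)(F)F)C(F)(F)F (its atoms are carried only in 20)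
Why: Detrifluoroacetylative diazo transfer, the standard way to α'-diazo enones, relies on kinetic enolisation of the methyl ketone, Claisen trifluoroacetylation to activate that carbon and sulfonyl azide transfer with loss of the trifluoroacetyl group, none of which touches the γ-stereocentre.

Step 14
Reactants: 21 (S,E)-1-diazo-5-[(tert-butyldimethylsilyl)oxy]-7-methyloct-3-en-2-one; 14 3-[(4-methoxybenzyl)oxy]prop-1-yn-1-yl ArB ether
Product: 26 3-(ArB-oxy)-6-[(1S)-1-{[tert-butyl(dimethyl)silyl]oxy}-3-methylbutyl]-2-{[(4-methoxybenzyl)oxy]methyl}phenol, via vinylketene 22 (not isolated), via vinylcyclobutenone 23 (not isolated), via dienylketene 24 (not isolated), via cyclohexadienone 25 (not isolated)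
Conditions: hν (λ ≥ 300 nm, medium-pressure Hg lamp, Pyrex), degassed CH2Cl2, rt, 14 (1.3 equiv); then toluene, 80–110 °C
Reagents that add atoms: none
Why: Light expels N2 from 21 and Wolff rearrangement (1,2-shift of the alkenyl group) gives vinylketene 22, whose carbonyl carbon (future C1) bonds to the nucleophilic β-carbon of ynol ether 14 (future C6, bearing CH2OPMB) while its α-carbon (C4) bonds to the oxygen-bearing alkyne carbon (C5) in a ketene–alkyne [2+2] cycloaddition that gives 4-vinylcyclobutenone 23. Four-electron electrocyclic opening of 23 (light or heat) gives dienylketene 24, six-electron disrotatory electrocyclisation joins C1 to C2 to give cyclohexadienone 25, and enolisation delivers phenol 26. The closest known reaction type is the Danheiser benzannulation in its photochemical Wolff (diazo ketone) form with alkoxy- and silyloxyalkynes, of which an aryl alkynyl ether is a less common member of the same substrate class. The transient four-membered ring closes by [2+2] cycloaddition and ring A, the only ring made in the route, closes by 6π electrocyclisation. No stereocentre is created, because the sp3 ring carbons of 23 and 25 disappear on aromatisation, and the silyloxy carbinol carbon from leucic acid lies outside the reacting π-system and has no acidic hydrogen, so its (S) configuration is carried through. The step needs regioselectivity in the [2+2], secured by the oxygen-induced polarisation of the ynol ether that puts the aryloxy carbon meta to the new hydroxyl with the CH2OPMB carbon between them, and chemoselectivity for the alkyne, secured by masking every hydroxyl and by exciting the diazo enone at ≥300 nm, away from the weaker arene absorptions.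

Step 15
Reactants: 26 ring A phenol
Product: 27 1-(ArB-oxy)-4-[(1S)-1-{[tert-butyl(dimethyl)silyl]oxy}-3-methylbutyl]-3-methoxy-2-{[(4-methoxybenzyl)oxy]methyl}benzene
Conditions: MeI, K2CO3, DMF, rt
Reagents that add atoms: iodomethane, CI
Why: Williamson methylation of the only free hydroxyl with the small electrophile MeI tolerates the two ortho substituents, and the neighbouring silyl group stays on the more basic alkyl oxygen.

Step 16
Reactants: 27 methyl ether
Product: 28 {6-(ArB-oxy)-3-[(1S)-1-{[tert-butyl(dimethyl)silyl]oxy}-3-methylbutyl]-2-methoxyphenyl}methanol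
Conditions: DDQ (1.2 equiv), CH2Cl2–pH 7 phosphate buffer, 0 °C
Reagents that add atoms: none
Why: Oxidative PMB cleavage by DDQ (hydride abstraction at the most electron-rich benzylic position, then hydrolysis) is selective over silyl, SEM and methyl ethers, and any over-oxidation of the freed alcohol only anticipates the next step.

Step 17
Reactants: 28 benzylic alcohol
Product: 29 6-(ArB-oxy)-3-[(1S)-1-{[tert-butyl(dimethyl)silyl]oxy}-3-methylbutyl]-2-methoxybenzaldehyde
Conditions: Dess–Martin periodinane, NaHCO3, CH2Cl2, 0 °C → rt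
Reagents that add atoms: none
Why: Dess–Martin oxidation takes the primary benzylic alcohol to the aldehyde under buffered, near-neutral conditions that spare silyl and SEM ethers.

Step 18
Reactants: 29 aldehyde
Product: 30 6-(ArB-oxy)-3-[(1S)-1-{[tert-butyl(dimethyl)silyl]oxy}-3-methylbutyl]-2-methoxybenzoic acid
Conditions: NaClO2, NaH2PO4, 2-methyl-2-butene, t-BuOH–H2O, rt
Reagents that add atoms: sodium chlorite, [Na+].[O-]Cl=O
Why: Pinnick oxidation converts even a di-ortho-substituted aryl aldehyde to the acid, with 2-methyl-2-butene scavenging HOCl so that the electron-rich rings are not chlorinated.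

Step 19
Reactants: 30 protected acid
Product: 31 6-[2-hydroxy-6-(hydroxymethyl)-4-methylphenoxy]-3-[(1S)-1-hydroxy-3-methylbutyl]-2-methoxybenzoic acid (target)
Conditions: n-Bu4NF (excess), THF–DMPU, 60 °C; aq. NH4Cl
Reagents that add atoms: none
Why: Fluoride cleaves both TBS ethers and triggers β-elimination of the SEM group (loss of Me3SiF, ethene and formaldehyde), an aryl SEM ether being the more labile kind because a phenoxide leaves, and no stereocentre is touched.

**Compound list**

1 | creosol (2-methoxy-4-methylphenol) | COc1cc(C)ccc1O | starting material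
2 | 2-(hydroxymethyl)-6-methoxy-4-methylphenol (present as its magnesium salt) | COc1cc(C)cc(CO)c1O | intermediate (not isolated)
3 | 2-hydroxy-3-methoxy-5-methylbenzaldehyde | COc1cc(C)cc(C=O)c1O | intermediate
4 | 2,3-dihydroxy-5-methylbenzaldehyde | Cc1cc(O)c(O)c(C=O)c1 | intermediate
5 | 2-hydroxy-5-methyl-3-{[2-(trimethylsilyl)ethoxy]methoxy}benzaldehyde | C[Si](C)(C)CCOCOc1cc(C)cc(C=O)c1O | intermediate
6 | 2-(hydroxymethyl)-4-methyl-6-{[2-(trimethylsilyl)ethoxy]methoxy}phenol | C[Si](C)(C)CCOCOc1cc(C)cc(CO)c1O | intermediate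
7 | ArB–OH, 2-{[(tert-butyldimethylsilyl)oxy]methyl}-4-methyl-6-{[2-(trimethylsilyl)ethoxy]methoxy}phenol | C[Si](C)(C)CCOCOc1cc(C)cc(CO[Si](C)(C)C(C)(C)C)c1O | intermediate
8 | trichloroethylene | ClC=C(Cl)Cl | starting material
9 | dichloroacetylene | ClC#CCl | intermediate (not isolated)
10 | (E)-1,2-dichloroethenyl ArB ether | C[Si](C)(C)CCOCOc1cc(C)cc(CO[Si](C)(C)C(C)(C)C)c1O/C(Cl)=C\Cl | intermediate
11 | chloroethynyl ArB ether | C[Si](C)(C)CCOCOc1cc(C)cc(CO[Si](C)(C)C(C)(C)C)c1OC#CCl | intermediate (not isolated)
12 | lithium (ArB-oxy)acetylide | C[Si](C)(C)CCOCOc1cc(C)cc(CO[Si](C)(C)C(C)(C)C)c1OC#C[Li] | intermediate (not isolated)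
13 | 3-(ArB-oxy)prop-2-yn-1-ol | C[Si](C)(C)CCOCOc1cc(C)cc(CO[Si](C)(C)C(C)(C)C)c1OC#CCO | intermediate
14 | 3-[(4-methoxybenzyl)oxy]prop-1-yn-1-yl ArB ether | C[Si](C)(C)CCOCOc1cc(C)cc(CO[Si](C)(C)C(C)(C)C)c1OC#CCOCc1ccc(OC)cc1 | intermediate
15 | (S)-leucic acid, (S)-2-hydroxy-4-methylpentanoic acid | CC(C)C[C@H](O)C(=O)O | starting material
16 | methyl (S)-2-hydroxy-4-methylpentanoate | CC(C)C[C@H](O)C(=O)OC | intermediate
17 | methyl (S)-2-[(tert-butyldimethylsilyl)oxy]-4-methylpentanoate | CC(C)C[C@H](O[Si](C)(C)C(C)(C)C)C(=O)OC | intermediate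
18 | (S)-2-[(tert-butyldimethylsilyl)oxy]-4-methylpentanal | CC(C)C[C@H](O[Si](C)(C)C(C)(C)C)C=O | intermediate
19 | (S,E)-5-[(tert-butyldimethylsilyl)oxy]-7-methyloct-3-en-2-one | CC(=O)/C=C/[C@@H](O[Si](C)(C)C(C)(C)C)CC(C)C | intermediate
20 | (S,E)-7-[(tert-butyldimethylsilyl)oxy]-1,1,1-trifluoro-9-methyldec-5-ene-2,4-dione | O=C(CC(=O)/C=C/[C@@H](O[Si](C)(C)C(C)(C)C)CC(C)C)C(F)(F)F | intermediate (not isolated)
21 | (S,E)-1-diazo-5-[(tert-butyldimethylsilyl)oxy]-7-methyloct-3-en-2-one | [N-]=[N+]=CC(=O)/C=C/[C@@H](O[Si](C)(C)C(C)(C)C)CC(C)C | intermediate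
22 | vinylketene, (S,E)-5-[(tert-butyldimethylsilyl)oxy]-7-methylocta-1,3-dien-1-one | O=C=C/C=C/[C@@H](O[Si](C)(C)C(C)(C)C)CC(C)C | intermediate (not isolated)
23 | 4-vinylcyclobutenone: 3-(ArB-oxy)-2-{[(4-methoxybenzyl)oxy]methyl}-4-[(S,E)-3-(silyloxy)-5-methylhex-1-enyl]cyclobut-2-en-1-one, ring C4 unassigned | O=C1C(COCc2ccc(OC)cc2)=C(Oc2c(OCOCC[Si](C)(C)C)cc(C)cc2CO[Si](C)(C)C(C)(C)C)C1/C=C/[C@@H](O[Si](C)(C)C(C)(C)C)CC(C)C | intermediate (not isolated)
24 | dienylketene from ring opening of 23 | O=C=C(COCc1ccc(OC)cc1)/C(Oc1c(OCOCC[Si](C)(C)C)cc(C)cc1CO[Si](C)(C)C(C)(C)C)=C\C=C\[C@@H](O[Si](C)(C)C(C)(C)C)CC(C)C | intermediate (not isolated)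
25 | cyclohexa-2,4-dien-1-one, keto tautomer of 26, ring C6 unassigned | O=C1C(COCc2ccc(OC)cc2)=C(Oc2c(OCOCC[Si](C)(C)C)cc(C)cc2CO[Si](C)(C)C(C)(C)C)C=CC1[C@@H](O[Si](C)(C)C(C)(C)C)CC(C)C | intermediate (not isolated)
26 | 3-(ArB-oxy)-6-[(1S)-1-{[tert-butyl(dimethyl)silyl]oxy}-3-methylbutyl]-2-{[(4-methoxybenzyl)oxy]methyl}phenol | Oc1c([C@@H](O[Si](C)(C)C(C)(C)C)CC(C)C)ccc(Oc2c(OCOCC[Si](C)(C)C)cc(C)cc2CO[Si](C)(C)C(C)(C)C)c1COCc1ccc(OC)cc1 | intermediate
27 | O-methyl ether of 26 | COc1c([C@@H](O[Si](C)(C)C(C)(C)C)CC(C)C)ccc(Oc2c(OCOCC[Si](C)(C)C)cc(C)cc2CO[Si](C)(C)C(C)(C)C)c1COCc1ccc(OC)cc1 | intermediate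
28 | {6-(ArB-oxy)-3-[(1S)-1-{[tert-butyl(dimethyl)silyl]oxy}-3-methylbutyl]-2-methoxyphenyl}methanol | COc1c([C@@H](O[Si](C)(C)C(C)(C)C)CC(C)C)ccc(Oc2c(OCOCC[Si](C)(C)C)cc(C)cc2CO[Si](C)(C)C(C)(C)C)c1CO | intermediate
29 | 6-(ArB-oxy)-3-[(1S)-1-{[tert-butyl(dimethyl)silyl]oxy}-3-methylbutyl]-2-methoxybenzaldehyde | COc1c([C@@H](O[Si](C)(C)C(C)(C)C)CC(C)C)ccc(Oc2c(OCOCC[Si](C)(C)C)cc(C)cc2CO[Si](C)(C)C(C)(C)C)c1C=O | intermediate
30 | 6-(ArB-oxy)-3-[(1S)-1-{[tert-butyl(dimethyl)silyl]oxy}-3-methylbutyl]-2-methoxybenzoic acid | COc1c([C@@H](O[Si](C)(C)C(C)(C)C)CC(C)C)ccc(Oc2c(OCOCC[Si](C)(C)C)cc(C)cc2CO[Si](C)(C)C(C)(C)C)c1C(=O)O | intermediate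
31 | 6-[2-hydroxy-6-(hydroxymethyl)-4-methylphenoxy]-3-[(1S)-1-hydroxy-3-methylbutyl]-2-methoxybenzoic acid | COc1c([C@@H](O)CC(C)C)ccc(Oc2c(O)cc(C)cc2CO)c1C(=O)O | target

**Step count and risks**

Total step count: 19. Longest linear sequence: 14 steps (creosol 1 to target 31 through steps 1–8 and 14–19); the leucic acid branch contributes steps 9–13.

Steps most likely to fail:

Step 14. Light may be absorbed unproductively by the three arene chromophores of 14. The aryl-conjugated ynol ether is also less electron-rich than an alkyl one, so it may trap ketene 22 more slowly than the ketene dimerises or acylates the product phenol. The fallback sets out from diazo enone 21 and returns at phenol 26; it keeps the same ring construction but makes the ketene in the dark from a different precursor. Compound 21 is irradiated alone in aqueous THF, so that ketene 22 is trapped by water as (S,E)-5-[(tert-butyldimethylsilyl)oxy]-7-methyloct-3-enoic acid F1. 1-Chloro-N,N,2-trimethylprop-1-en-1-amine in CH2Cl2 converts it under neutral conditions into (S,E)-5-[(tert-butyldimethylsilyl)oxy]-7-methyloct-3-enoyl chloride F2. Slow addition of F2 to Et3N and an excess of 14 in toluene (rt, then 80 °C) regenerates 22 by dehydrochlorination at low stationary concentration, and the sequence 23, 24, 25 then leads to 26.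

Step 7. Lithium acetylide 12 may decompose, by expulsion of the phenoxide or by competing lithiation next to the SEM ether, before the slowly depolymerising paraformaldehyde traps it. The γ-hydroxy ynol ether 13 may also rearrange to an acrylate (Meyer–Schuster type) on contact with acid during isolation. The fallback sets out from phenol 7 and returns at ynol ether 14, avoiding organolithium reagents and the free propargylic alcohol. Ramirez olefination (CBr4, PPh3, CH2Cl2) of 2-[(4-methoxybenzyl)oxy]acetaldehyde gives 1-{[(3,3-dibromoprop-2-en-1-yl)oxy]methyl}-4-methoxybenzene F3. Copper-catalysed C–O coupling of 7 with F3 (CuI with monovalent copper as catalyst, 2,2'-bipyridine, K3PO4, toluene, 110 °C) should replace the bromine trans to the CH2OPMB group and give (Z)-1-bromo-3-[(4-methoxybenzyl)oxy]prop-1-en-1-yl ArB ether F4, the O–C bond again being made on a non-aromatic carbon. KOt-Bu in THF then eliminates HBr anti to give 14.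

Step 19. Fluoride-induced fragmentation of the hindered aryl SEM ether may be sluggish, and the polyfunctional product may degrade on prolonged heating with basic n-Bu4NF. The fallback sets out from acid 30 and returns at target 31 by a staged deprotection with a different cleavage mechanism for SEM. HF·pyridine in THF–pyridine at 0 °C → rt removes only the two TBS ethers, giving 3-[(1S)-1-hydroxy-3-methylbutyl]-6-[2-(hydroxymethyl)-4-methyl-6-{[2-(trimethylsilyl)ethoxy]methoxy}phenoxy]-2-methoxybenzoic acid F5. MgBr2·OEt2 in Et2O–MeNO2 at rt then removes the SEM group by chelation-assisted Lewis-acid cleavage, followed by aqueous work-up, to give 31.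

**Further compounds**

F1 | step 14 | (S,E)-5-[(tert-butyldimethylsilyl)oxy]-7-methyloct-3-enoic acid | OC(=O)C/C=C/[C@@H](O[Si](C)(C)C(C)(C)C)CC(C)C
F2 | step 14 | (S,E)-5-[(tert-butyldimethylsilyl)oxy]-7-methyloct-3-enoyl chloride | ClC(=O)C/C=C/[C@@H](O[Si](C)(C)C(C)(C)C)CC(C)C
F3 | step 7 | 1-{[(3,3-dibromoprop-2-en-1-yl)oxy]methyl}-4-methoxybenzene | COc1ccc(COCC=C(Br)Br)cc1
F4 | step 7 | (Z)-1-bromo-3-[(4-methoxybenzyl)oxy]prop-1-en-1-yl ArB ether | C[Si](C)(C)CCOCOc1cc(C)cc(CO[Si](C)(C)C(C)(C)C)c1O/C(Br)=C/COCc1ccc(OC)cc1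
F5 | step 19 | 3-[(1S)-1-hydroxy-3-methylbutyl]-6-[2-(hydroxymethyl)-4-methyl-6-{[2-(trimethylsilyl)ethoxy]methoxy}phenoxy]-2-methoxybenzoic acid | COc1c([C@@H](O)CC(C)C)ccc(Oc2c(OCOCC[Si](C)(C)C)cc(C)cc2CO)c1C(=O)O
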